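**Retrosynthetic overview**
1. Target 11 ⇒ seco-enol 10. The last bond made is O1–C2 (spiro), by Markovnikov addition of the triketone enol O–H across the pinene C2=C3 bond (6-exo); this closes the dihydropyran, the only ring built in the route.
2. 10 ⇒ ene-trione 8 + isobutyl nucleophile (Cu-catalysed asymmetric conjugate addition sets the side-chain centre).
3. 8 ⇒ syncarpic acid 4 + aldehyde 6 (Knoevenagel); 6 ⇐ (−)-nopol 5, which brings the intact pinane and both bridgehead centres.
4. 4 ⇐ phloroacetophenone 1 (fourfold C-methylation, then deacetylation); the carbocyclic trione and the pinane bicycle therefore exist before the pyran is closed.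

Assumption: the sense of induction of the chiral catalysts in steps 5 and 6 cannot be predicted for these substrates; in step 5 the enantiomer written is tried first and its mirror image is used if the first run shows the opposite sense.

**Step 1**
Reactants: 1 2,4,6-trihydroxyacetophenone (phloroacetophenone, sold as the monohydrate); 2 iodomethane
Product: 3 2-acetyl-3-hydroxy-4,4,6,6-tetramethylcyclohex-2-ene-1,5-dione (acetylsyncarpic acid)
Conditions: NaOMe (6 equiv), MeI (8 equiv), MeOH, 0 °C → reflux; aq HCl work-up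
Reagents that add atoms: iodomethane CI
Why: Exhaustive dearomatising C-methylation of the phloroglucinol polyanion; the acetyl group blocks the third ring carbon, so exactly four methyl groups enter, two on each free ring carbon.

**Step 2**
Reactants: 3 acetylsyncarpic acid
Product: 4 syncarpic acid, drawn as the enol 3-hydroxy-4,4,6,6-tetramethylcyclohex-2-ene-1,5-dione
Conditions: 6 M aq HCl, reflux
Reagents that add atoms: none
Why: Acid-promoted retro-Claisen deacylation removes the exocyclic acetyl group as acetic acid; the ring acyl bonds are flanked by quaternary carbons and stay intact.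

**Step 3**
Reactants: 5 (1R)-(−)-nopol, 2-[(1R,5S)-6,6-dimethylbicyclo[3.1.1]hept-2-en-2-yl]ethanol
Product: 6 2-[(1R,5S)-6,6-dimethylbicyclo[3.1.1]hept-2-en-2-yl]acetaldehyde
Conditions: IBX (1.5 equiv), DMSO, 23 °C; used crude the same day
Reagents that add atoms: none
Why: IBX oxidation of a primary alcohol to the aldehyde under neutral conditions, which leaves the β,γ-alkene out of conjugation and both pinane centres untouched.

**Step 4**
Reactants: 4 syncarpic acid; 6 pinenyl acetaldehyde
Product: 8 2,2,4,4-tetramethyl-6-{2-[(1R,5S)-6,6-dimethylbicyclo[3.1.1]hept-2-en-2-yl]ethylidene}cyclohexane-1,3,5-trione (ene-trione), via piperidine Mannich base 7 (not isolated)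
Conditions: piperidine (1.05 equiv), CH2Cl2, 0 °C; then cold 1 M HCl wash, dry, use at once
Reagents that add atoms: none
Why: Knoevenagel condensation run through the Mannich base: syncarpate captures the piperidine iminium of 6 to give 7, which shields the product from a second Michael addition, and the acid wash expels piperidine to release 8; no stereocentre forms because the two acyl arms on the exocyclic C=C are identical.

**Step 5**
Reactants: 8 ene-trione; 9 isobutylmagnesium bromide
Product: 10 3-hydroxy-2-{(2S)-1-[(1R,5S)-6,6-dimethylbicyclo[3.1.1]hept-2-en-2-yl]-4-methylpentan-2-yl}-4,4,6,6-tetramethylcyclohex-2-ene-1,5-dione (seco-enol)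
Conditions: i-Bu2Zn (1.5 equiv; from 9 + ZnCl2, Et2O, then 1,4-dioxane, filter), Cu(OTf)2 (3 mol %), (S,R,R)-binaphthyl bis(1-phenylethyl)phosphoramidite (6 mol %), toluene, −78 → −30 °C; aq NH4Cl/HCl
Reagents that add atoms: isobutylmagnesium bromide CC(C)C[Mg]Br (transferred as diisobutylzinc CC(C)C[Zn]CC(C)C made from it in the flask)
Why: Cu/phosphoramidite-catalysed asymmetric conjugate addition of a dialkylzinc to a doubly activated alkylidene (the reaction type established for alkylidene Meldrum's acids and malonates); the chiral Cu–alkyl delivers isobutyl to one face of the exocyclic C=C and sets the (S) side-chain centre under catalyst control, since the remote pinane gives no bias.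

**Step 6**
Reactants: 10 seco-enol
Product: 11 (1R,2R,4'S,5S)-6,6,6',6',8',8'-hexamethyl-4'-(2-methylpropyl)-3',4'-dihydrospiro[bicyclo[3.1.1]heptane-2,2'-chromene]-5',7'(6'H,8'H)-dione (target)
Conditions: confined chiral imidodiphosphorimidate Brønsted acid (IDPi, 5 mol %; the enantiomer that gives the (R) spiro centre of 11), cyclohexane, 5 Å MS, 0 → 25 °C
Reagents that add atoms: none
Why: Proposed new method: the confined acid is proposed to protonate C-3 of the strained trisubstituted pinene alkene while its basic P=N/S=O site holds the enol O–H, so that C-3–H and O–C-2 bond formation merge into one asynchronous, ion-paired 6-exo-trig Markovnikov event with no free pinan-2-yl cation (hence no cyclobutane opening or Wagner–Meerwein shift), the enol oxygen entering C-2 on the face anti to the gem-dimethyl bridge and so setting the spiro centre as (R); the closest known reaction types are IDPi-catalysed intramolecular hydroalkoxylation of unactivated alkenols and the acid-mediated cyclisation of 2-prenyl-1,3-diones (lapachol type) to pyrans, neither shown for an enol donor on a pinene alkene.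

**Compound list**
1 | 2,4,6-trihydroxyacetophenone | CC(=O)c1c(O)cc(O)cc1O | starting material
2 | iodomethane | CI | starting material
3 | 2-acetyl-3-hydroxy-4,4,6,6-tetramethylcyclohex-2-ene-1,5-dione (acetylsyncarpic acid) | CC(=O)C1=C(O)C(C)(C)C(=O)C(C)(C)C1=O | intermediate
4 | syncarpic acid, 3-hydroxy-4,4,6,6-tetramethylcyclohex-2-ene-1,5-dione | OC1=CC(=O)C(C)(C)C(=O)C1(C)C | intermediate
5 | (1R)-(−)-nopol, 2-[(1R,5S)-6,6-dimethylbicyclo[3.1.1]hept-2-en-2-yl]ethanol | OCCC1=CC[C@H]2C[C@@H]1C2(C)C | starting material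
6 | 2-[(1R,5S)-6,6-dimethylbicyclo[3.1.1]hept-2-en-2-yl]acetaldehyde | O=CCC1=CC[C@H]2C[C@@H]1C2(C)C | intermediate
7 | 3-hydroxy-2-{2-[(1R,5S)-6,6-dimethylbicyclo[3.1.1]hept-2-en-2-yl]-1-(piperidin-1-yl)ethyl}-4,4,6,6-tetramethylcyclohex-2-ene-1,5-dione (Mannich base, both epimers at the amino carbon) | OC1=C(C(CC2=CC[C@H]3C[C@@H]2C3(C)C)N2CCCCC2)C(=O)C(C)(C)C(=O)C1(C)C | intermediate (not isolated)
8 | 2,2,4,4-tetramethyl-6-{2-[(1R,5S)-6,6-dimethylbicyclo[3.1.1]hept-2-en-2-yl]ethylidene}cyclohexane-1,3,5-trione | O=C1C(=CCC2=CC[C@H]3C[C@@H]2C3(C)C)C(=O)C(C)(C)C(=O)C1(C)C | intermediate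
9 | isobutylmagnesium bromide | CC(C)C[Mg]Br | starting material
10 | 3-hydroxy-2-{(2S)-1-[(1R,5S)-6,6-dimethylbicyclo[3.1.1]hept-2-en-2-yl]-4-methylpentan-2-yl}-4,4,6,6-tetramethylcyclohex-2-ene-1,5-dione | CC(C)C[C@@H](CC1=CC[C@H]2C[C@@H]1C2(C)C)C1=C(O)C(C)(C)C(=O)C(C)(C)C1=O | intermediate
11 | (1R,2R,4'S,5S)-6,6,6',6',8',8'-hexamethyl-4'-(2-methylpropyl)-3',4'-dihydrospiro[bicyclo[3.1.1]heptane-2,2'-chromene]-5',7'(6'H,8'H)-dione | CC(C)C[C@H]1C[C@@]2(CC[C@H]3C[C@@H]2C3(C)C)OC2=C1C(=O)C(C)(C)C(=O)C2(C)C | target

**Totals**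
Total steps: 6. Longest linear sequence: 5 (1 → 3 → 4 → 8 → 10 → 11); the nopol branch joins after one step.

**Steps most likely to fail**

Step 6 (the new hydroalkoxylation). If the proton transfer is not tightly coupled to C–O bond formation, the pinan-2-yl cation opens to p-menthadienes, or fragments back to β-pinene and an alkylidene trione and scrambles the side-chain centre. The fallback uses known chemistry and sets out from 10. Mukaiyama hydration (Co(acac)2 cat., PhSiH3, O2, THF/i-PrOH, 0 °C → 23 °C) puts oxygen on the tertiary C-2 radical from the face anti to the gem-dimethyl bridge. This gives 3-hydroxy-2-{(2S)-1-[(1R,2R,5S)-2-hydroxy-6,6-dimethylbicyclo[3.1.1]heptan-2-yl]-4-methylpentan-2-yl}-4,4,6,6-tetramethylcyclohex-2-ene-1,5-dione F4. PPTS (cat.), toluene, 4 Å MS, 60 °C then closes the hemiketal onto the ring carbonyl and dehydrates it to the vinylogous ester, with the carbinol C–O bond retained. The fallback comes back to the route at 11.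

Step 5 (facial control in the conjugate addition). The acceptor is new for this catalyst class and the selectivity may be low. The fallback sets out from 8 and gives up catalyst control in favour of separation, using the enantiopure pinane as a built-in resolving group. i-BuMgBr with CuBr·SMe2 (10 mol %) in THF at −78 °C, without chiral ligand, gives 10 together with 3-hydroxy-2-{(2R)-1-[(1R,5S)-6,6-dimethylbicyclo[3.1.1]hept-2-en-2-yl]-4-methylpentan-2-yl}-4,4,6,6-tetramethylcyclohex-2-ene-1,5-dione F2. The mixture is cyclised as in step 6. The target is then separated by chromatography from its diastereomer (1R,2R,4'R,5S)-6,6,6',6',8',8'-hexamethyl-4'-(2-methylpropyl)-3',4'-dihydrospiro[bicyclo[3.1.1]heptane-2,2'-chromene]-5',7'(6'H,8'H)-dione F3. The fallback comes back to the route at 11.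

Step 4 (lability of ene-trione 8). Its doubly allylic CH2 can tautomerise to a conjugated dienyl enol that no longer accepts nucleophiles, and 8 can add a second syncarpate. The fallback sets out from 4 and 6 and replaces free 8 by a storable masked form. Three-component condensation with p-toluenesulfinic acid (CH2Cl2, MgSO4, 23 °C) gives crystalline 3-hydroxy-2-{2-[(1R,5S)-6,6-dimethylbicyclo[3.1.1]hept-2-en-2-yl]-1-(4-methylbenzenesulfonyl)ethyl}-4,4,6,6-tetramethylcyclohex-2-ene-1,5-dione F1. Under the step 5 conditions with one extra equivalent of i-Bu2Zn, F1 loses sulfinate, so 8 forms only transiently in the presence of the copper catalyst and is trapped at once. The fallback comes back to the route at 10.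

**Further compounds**
F1 | step 4 | 3-hydroxy-2-{2-[(1R,5S)-6,6-dimethylbicyclo[3.1.1]hept-2-en-2-yl]-1-(4-methylbenzenesulfonyl)ethyl}-4,4,6,6-tetramethylcyclohex-2-ene-1,5-dione | Cc1ccc(cc1)S(=O)(=O)C(CC1=CC[C@H]2C[C@@H]1C2(C)C)C1=C(O)C(C)(C)C(=O)C(C)(C)C1=O
F2 | step 5 | 3-hydroxy-2-{(2R)-1-[(1R,5S)-6,6-dimethylbicyclo[3.1.1]hept-2-en-2-yl]-4-methylpentan-2-yl}-4,4,6,6-tetramethylcyclohex-2-ene-1,5-dione | CC(C)C[C@H](CC1=CC[C@H]2C[C@@H]1C2(C)C)C1=C(O)C(C)(C)C(=O)C(C)(C)C1=O
F3 | step 5 | (1R,2R,4'R,5S)-6,6,6',6',8',8'-hexamethyl-4'-(2-methylpropyl)-3',4'-dihydrospiro[bicyclo[3.1.1]heptane-2,2'-chromene]-5',7'(6'H,8'H)-dione | CC(C)C[C@@H]1C[C@@]2(CC[C@H]3C[C@@H]2C3(C)C)OC2=C1C(=O)C(C)(C)C(=O)C2(C)C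
F4 | step 6 | 3-hydroxy-2-{(2S)-1-[(1R,2R,5S)-2-hydroxy-6,6-dimethylbicyclo[3.1.1]heptan-2-yl]-4-methylpentan-2-yl}-4,4,6,6-tetramethylcyclohex-2-ene-1,5-dione | CC(C)C[C@@H](C[C@]1(O)CC[C@H]2C[C@@H]1C2(C)C)C1=C(O)C(C)(C)C(=O)C(C)(C)C1=O
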